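Readings and results were computed for substances that don't exist, and the scatter is random.

The vessel was closed and stirred at constant volume, with the gas phase held, and you asked me for a quick number with your hunch beside it.

| flask | substrate | gas phase | catalyst | added ligand | remark | time |
|---|---|---|---|---|---|---|
| midnight | 0.050 M | 16 mM (held) | 0.25 mM | 1.1 mM | the very flask that is asked about, followed so far |  |
| flask | 0.050 M | 16 mM (held) | 0.25 mM | 1.1 mM |  | 4.0 h |

midnight run (percent of the substrate charged)

| time / min | product / % | substrate / % |
|---|---|---|
| 5.00 | 0 | 98.0 |
| 10.0 | 1.1 | 94.6 |
| 15.0 | 2.5 | 93.8 |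
| 20.0 | 3.4 | 90.9 |
| 25.0 | 4.1 | 88.4 |
| 30.0 | 5.9 | 85.9 |

(scatter of a reading: 0.5 percentage points)

- at the start none of the gas phase is in solution

* product at 4.0 h, in percent of the substrate charged
* the change that raises the amount of product at 4.0 h, in percent of the substrate charged most ("none" if none brings more than 2 percentage points) (zeta / delta / eta / none)
* amount of product at 4.0 h, in percent of the substrate charged, after zeta

- zeta: doubling the saturation concentration of gas phase, all else as stated
- delta: doubling the transfer coefficient of the gas phase, all else as stated
- eta: doubling the amount of catalyst, all else as stated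

In the midnight run substrate fell from the first reading, yet product still read 0 % at 5.00 min. By 30.0 min the substrate lost was 14.1 %, more than the 5.9 % of product. So I carried one ratio, which read 0.720 there: ω, the product odds, a form of selectivity, is product divided by substrate lost and not found as product. I took it as a reading, with the scatter of 0.5 percentage points on each value, and held it steady.

k, first-order fall of substrate to the last reading: 0.00507 min⁻¹

Substrate left at 4.0 h: 29.6 %

Product at 4.0 h, substrate lost times ω over one plus ω: 29.4 %

The single run varied no setting, so I put no number on the changes.

The forecast gave 62 %, chose eta, and gave 67 % after zeta: “The first step limits the rate, so more catalyst helps most”. My 29.4 % was lower than its figure.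

The flask gave 34.2 %, and 56.0 % after zeta. The best change was eta, which gained 29 points, more than zeta's 22 points or delta's 0.55 points.

    gas phase ⇌ dissolved gas, rate k1*(csat - [dissolved gas]) (kL = 0.00450 s⁻¹)
    substrate + dissolved gas + catalyst → catalyst + product (k = 89.0 M⁻² s⁻¹)
    2 substrate → homo dimer (k = 4.90 × 10⁻⁴ M⁻¹ s⁻¹)
    catalyst + added ligand ⇌ idle complex, settled at all times (K = 8900 M⁻¹)

At 4.00 h the flask held 28.9 % as homo dimer, and ω stood at 1.18. In the scheme catalyst appears in the product step and not in the homo dimer step. So for the neighbour flask with 6.3 × 10⁻⁵ M of catalyst I scaled ω by the catalyst charged, to 0.181. Its substrate lost, 46.9 %, then gave 7.20 % of product. That neighbour flask held 8.84 % of product and 38.0 % as homo dimer, an ω of 0.232.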